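The molecule is divided at the acrylate ester C–O bond into acid 19 (ring A half) and spiro-epoxide lactone 32 (rings B and C), which are united by carboxylate opening of the epoxide. Ring A is closed late at its sp3–sp2 bond C6–C1 (cyclohexene numbering, C1 bearing CH2OH): hydroboration of the terminal olefin of the acyclic (Z)-2-iodo-2,6-dienol 11 and intramolecular B-alkyl Suzuki–Miyaura coupling give the cyclohexene in one operation. The step exploits the endocyclic trisubstituted olefin C1=C2 flanked by the ring methylene C6; the cis C3/C4 stereocentres come from one organocatalytic Michael addition and the olefin geometry from a trans-hydrostannation.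

Key step: step 7

Remark: ring A is the cyclohexene of the acyl half, ring B the cyclohexane and ring C the seven-membered lactone of the alcohol half; 28 is drawn as its lactol tautomer; the amine catalyst, 15, 16, 23 and 30 are taken as commercial.

Step 1
Reactants: 1 tert-butyldimethyl(prop-2-yn-1-yloxy)silane
Product: 2 4-[(tert-butyldimethylsilyl)oxy]but-2-ynal
Conditions: n-BuLi, THF, −78 °C; DMF; inverse quench into aq. KH2PO4
Reagents that add atoms: N,N-dimethylformamide, CN(C)C=O
Why: Formylation of the lithium acetylide with DMF should give the ynal once the hemiaminal collapses on buffered work-up.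

Step 2
Reactants: 2 4-[(tert-butyldimethylsilyl)oxy]but-2-ynal; 3 nitromethane
Product: 5 tert-butyldimethyl{[(4E)-5-nitropent-4-en-2-yn-1-yl]oxy}silane, via nitro alcohol 4 (not isolated)
Conditions: Et3N (10 mol%), THF, 0 °C; then MsCl, Et3N, CH2Cl2, −20 °C
Reagents that add atoms: none
Why: Henry reaction followed by mesylation and E1cB elimination should give the conjugated nitroenyne in its thermodynamically preferred E geometry.

Step 3
Reactants: 5 tert-butyldimethyl{[(4E)-5-nitropent-4-en-2-yn-1-yl]oxy}silane; 6 3-methylbutanal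
Product: 7 (2R,3S)-6-[(tert-butyldimethylsilyl)oxy]-3-(nitromethyl)-2-(propan-2-yl)hex-4-ynal
Conditions: (S)-α,α-diphenylprolinol trimethylsilyl ether (10 mol%), 4-nitrophenol (10 mol%), toluene, 0 °C
Reagents that add atoms: none
Why: Enamine-catalysed asymmetric Michael addition: the bulky group of the (S)-pyrrolidine shields one face of the E-enamine and the acyclic synclinal approach to the nitroalkene should give the syn (2R,3S) adduct by exclusive 1,4-addition, which sets both ring A stereocentres.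

Step 4
Reactants: 7 (2R,3S)-6-[(tert-butyldimethylsilyl)oxy]-3-(nitromethyl)-2-(propan-2-yl)hex-4-ynal
Product: 8 tert-butyldimethyl{[(4S,5S)-4-(nitromethyl)-5-(propan-2-yl)hept-6-en-2-yn-1-yl]oxy}silane
Conditions: Me3SiCHN2, PPh3, i-PrOH, RhCl(PPh3)3 (2.5 mol%), THF, 20 °C
Reagents that add atoms: (trimethylsilyl)diazomethane, C[Si](C)(C)C=[N+]=[N-]
Why: Rhodium-catalysed methylenation (a Wittig olefination in which Ph3P=CH2 is generated under neutral conditions) should convert the aldehyde into the terminal alkene without epimerizing the α-stereocentre or engaging the acidic nitromethyl group.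

Step 5
Reactants: 8 tert-butyldimethyl{[(4S,5S)-4-(nitromethyl)-5-(propan-2-yl)hept-6-en-2-yn-1-yl]oxy}silane
Product: 9 (4S,5S)-4-(dimethoxymethyl)-5-(propan-2-yl)hept-6-en-2-yn-1-ol
Conditions: NaOMe, MeOH, 0 °C; then added to H2SO4/MeOH, −40 °C to 20 °C
Reagents that add atoms: methanol, CO
Why: Nef reaction: the sodium nitronate is solvolysed in strongly acidic methanol to the dimethyl acetal, the same medium cleaves the primary silyl ether, and the masked aldehyde keeps the propargylic stereocentre from epimerizing.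

Step 6
Reactants: 9 (4S,5S)-4-(dimethoxymethyl)-5-(propan-2-yl)hept-6-en-2-yn-1-ol
Product: 11 (2Z,4S,5S)-4-(dimethoxymethyl)-2-iodo-5-(propan-2-yl)hepta-2,6-dien-1-ol, via alkenylstannane 10 (not isolated)
Conditions: Bu3SnH, [Cp*RuCl]4 (2.5 mol%), CH2Cl2, 20 °C; then I2, 0 °C
Reagents that add atoms: iodine, II
Why: Hydroxyl-assisted ruthenium-catalysed trans-hydrostannation should place tin on the alkyne carbon proximal to the OH group and hydrogen anti to it, and iododestannylation with retention then gives the Z iodoalkene with iodine cis to C4.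

Step 7
Reactants: 11 (2Z,4S,5S)-4-(dimethoxymethyl)-2-iodo-5-(propan-2-yl)hepta-2,6-dien-1-ol
Product: 13 [(3S,4R)-3-(dimethoxymethyl)-4-(propan-2-yl)cyclohex-1-en-1-yl]methanol, via alkylborane 12 (not isolated)
Conditions: 9-BBN (2.4 equiv), THF, 20 °C; then slow addition to Pd(dppf)Cl2 (10 mol%), AsPh3, Cs2CO3, DMF/THF/H2O, 45 °C, 0.01 M
Reagents that add atoms: none
Why: 9-BBN should add chemoselectively and anti-Markovnikov to the monosubstituted C6=C7 olefin (the trisubstituted iodoalkene is inert, the hydroxyl is tied up as a borinate) to give primary alkylborane 12; zerovalent palladium then inserts into the C2–I bond, base-activated boron-to-palladium transmetalation delivers C7, and reductive elimination forms the C2–C7 σ-bond. The closest known reaction type is the hydroboration/intramolecular B-alkyl Suzuki–Miyaura cyclization of ω-alkenyl haloalkenes to cycloalkenes. Ring A closes as a six-membered carbocycle by reductive elimination from a seven-membered alkyl(alkenyl)palladacycle, the olefin ending endocyclic. No stereocentre is created: C4 and C5 of 11 (C3 and C4 of 13) were fixed in step 3 and cannot epimerize because the formyl group is masked as its acetal. The step needs retention of the Z iodoalkene geometry (iodine cis to C4, set in step 6), which alone permits a cis ring olefin, and intra- over intermolecular coupling, which slow addition at high dilution and the fast six-membered closure should secure; the bidentate dppf ligand should suppress β-hydride elimination.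

Step 8
Reactants: 13 [(3S,4R)-3-(dimethoxymethyl)-4-(propan-2-yl)cyclohex-1-en-1-yl]methanol
Product: 14 (1S,6R)-3-(hydroxymethyl)-6-(propan-2-yl)cyclohex-2-ene-1-carbaldehyde
Conditions: Amberlyst-15 (cat.), acetone/H2O, 0 °C to 20 °C; crude aldehyde used at once
Reagents that add atoms: water, O
Why: Acid-catalysed acetal hydrolysis under mild heterogeneous conditions should release the β,γ-unsaturated aldehyde without olefin migration or epimerization at C1.

Step 9
Reactants: 14 (1S,6R)-3-(hydroxymethyl)-6-(propan-2-yl)cyclohex-2-ene-1-carbaldehyde; 15 ethyl 2-(diethoxyphosphoryl)prop-2-enoate; 16 (4-methoxyphenyl)methanol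
Product: 18 ethyl (2E)-3-[(1S,6R)-3-(hydroxymethyl)-6-(propan-2-yl)cyclohex-2-en-1-yl]-2-{[(4-methoxyphenyl)methoxy]methyl}prop-2-enoate, via sodium phosphonate 17 (not isolated)
Conditions: 16, NaH, THF, 0 °C; 15, 0 °C; then 14, −78 °C to 0 °C
Reagents that add atoms: none
Why: Tandem oxa-Michael/Horner–Wadsworth–Emmons reaction: the alkoxide adds to the phosphonoacrylate to give the stabilized carbanion 17, which should olefinate the α-branched aldehyde with E selectivity (ester trans to ring A) while being too weakly basic to epimerize the α-stereocentre.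

Step 10
Reactants: 18 ethyl (2E)-3-[(1S,6R)-3-(hydroxymethyl)-6-(propan-2-yl)cyclohex-2-en-1-yl]-2-{[(4-methoxyphenyl)methoxy]methyl}prop-2-enoate
Product: 19 (2E)-3-[(1S,6R)-3-(hydroxymethyl)-6-(propan-2-yl)cyclohex-2-en-1-yl]-2-{[(4-methoxyphenyl)methoxy]methyl}prop-2-enoic acid
Conditions: LiOH, THF/MeOH/H2O, 20 °C; then 1 M HCl to pH 3
Reagents that add atoms: lithium hydroxide, [Li+].[OH-]
Why: Saponification of the only ester present; the 4-methoxybenzyl ether and the free allylic alcohol are inert to aqueous LiOH.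

Step 11
Reactants: 6 3-methylbutanal; 20 but-3-en-2-one
Product: 22 (4S)-4-(propan-2-yl)cyclohex-2-en-1-one, via keto aldehyde 21 (not isolated)
Conditions: (S)-α,α-diphenylprolinol trimethylsilyl ether (5 mol%), ethyl 3,4-dihydroxybenzoate (20 mol%), neat, 4 °C; then KOH, Bu4NOH (cat.), Et2O/THF/H2O, 40 °C
Reagents that add atoms: none
Why: Enamine-catalysed Michael addition to the enone sets the isopropyl-bearing stereocentre with the same facial bias as in step 3, and base-mediated intramolecular aldol condensation of the keto aldehyde then closes the cyclohexenone (Robinson-type annulation).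

Step 12
Reactants: 22 (4S)-4-(propan-2-yl)cyclohex-2-en-1-one; 23 propa-1,2-diene
Product: 24 (1R,5S,6S)-8-methylidene-5-(propan-2-yl)bicyclo[4.2.0]octan-2-one
Conditions: hν (medium-pressure Hg lamp, Pyrex filter), THF, −78 °C
Reagents that add atoms: none
Why: Enone–allene [2+2] photocycloaddition: the head-to-head mode bonds the central allene carbon to the α-carbon, the new bond at the β-carbon should form anti to the neighbouring isopropyl group, and the four-membered ring is necessarily cis-fused, so C1 and C6 end cis to each other and C6 trans to isopropyl.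

Step 13
Reactants: 24 (1R,5S,6S)-8-methylidene-5-(propan-2-yl)bicyclo[4.2.0]octan-2-one
Product: 25 (1R,2R,5S,6S)-8-methylidene-5-(propan-2-yl)spiro[bicyclo[4.2.0]octane-2,2'-oxirane]
Conditions: ClCH2I, MeLi·LiBr, THF, −78 °C to 20 °C
Reagents that add atoms: chloroiodomethane, ClCI
Why: Chloromethyllithium (a carbenoid made in situ by iodine–lithium exchange) should add to the ketone from the convex face of the cis-fused bicycle, anti to the cyclobutane, and the chlorohydrin alkoxide closes to the spiro-epoxide (Darzens-type epoxidation), placing the oxygen cis and the CH2 trans to the C1–C8 bond.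

Step 14
Reactants: 25 (1R,2R,5S,6S)-8-methylidene-5-(propan-2-yl)spiro[bicyclo[4.2.0]octane-2,2'-oxirane]
Product: 26 (1S,2R,5S,6S)-5-(propan-2-yl)spiro[bicyclo[4.2.0]octane-2,2'-oxiran]-8-one
Conditions: O3, CH2Cl2/MeOH, −78 °C; then Me2S, −78 °C to 20 °C
Reagents that add atoms: ozone, [O-][O+]=O
Why: Ozonolysis with reductive work-up cleaves the only olefin to the cyclobutanone; the epoxide is inert to ozone.

Step 15
Reactants: 26 (1S,2R,5S,6S)-5-(propan-2-yl)spiro[bicyclo[4.2.0]octane-2,2'-oxiran]-8-one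
Product: 27 trimethyl{[(1S,2R,5S,6R)-5-(propan-2-yl)spiro[bicyclo[4.2.0]oct-7-ene-2,2'-oxiran]-8-yl]oxy}silane
Conditions: LiN(SiMe3)2, Me3SiCl, THF, −78 °C
Reagents that add atoms: chlorotrimethylsilane, C[Si](C)(C)Cl
Why: Kinetic deprotonation with in situ silylation should occur at the unhindered C7 methylene and not at the ring-fusion C1–H next to the quaternary spiro centre, giving the cyclobutene silyl enol ether.

Step 16
Reactants: 27 trimethyl{[(1S,2R,5S,6R)-5-(propan-2-yl)spiro[bicyclo[4.2.0]oct-7-ene-2,2'-oxiran]-8-yl]oxy}silane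
Product: 28 lactol tautomer of (3R,4S,5S,6S)-5-formyl-6-(propan-2-yl)-1-oxaspiro[2.5]octane-4-carboxylic acid
Conditions: O3, CH2Cl2, −78 °C; then Me2S; aqueous work-up at pH 5
Reagents that add atoms: ozone, [O-][O+]=O
Why: Ozonolysis of the silyl enol ether cleaves C7=C8 into a carboxylic acid (C8) and an aldehyde (C7) which, being cis on ring B, should collapse to the lactol, and this masks the acid from the epoxide.

Step 17
Reactants: 28 lactol tautomer of (3R,4S,5S,6S)-5-formyl-6-(propan-2-yl)-1-oxaspiro[2.5]octane-4-carboxylic acid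
Product: 29 (3R,4S,5S,6S)-5-ethenyl-6-(propan-2-yl)-1-oxaspiro[2.5]octane-4-carboxylic acid
Conditions: Ph3PCH3Br, KN(SiMe3)2, THF, 0 °C; then 28, −78 °C to 20 °C; NaH2PO4 work-up
Reagents that add atoms: methyltriphenylphosphonium bromide, C[P+](c1ccccc1)(c1ccccc1)c1ccccc1.[Br-]
Why: Wittig methylenation of a lactol: the ylide opens 28 to the formyl carboxylate and olefinates the aldehyde, the carboxylate-bearing centre not being enolizable under these conditions.

Step 18
Reactants: 29 (3R,4S,5S,6S)-5-ethenyl-6-(propan-2-yl)-1-oxaspiro[2.5]octane-4-carboxylic acid; 30 tert-butyl 2-(bromomethyl)prop-2-enoate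
Product: 31 tert-butyl 2-({[(3R,4S,5S,6S)-5-ethenyl-6-(propan-2-yl)-1-oxaspiro[2.5]octane-4-carbonyl]oxy}methyl)prop-2-enoate
Conditions: K2CO3, DMF, 0 °C to 20 °C
Reagents that add atoms: none
Why: SN2 O-alkylation of the potassium carboxylate by the activated allylic bromide; the weak base leaves the epoxide and the α-stereocentre untouched.

Step 19
Reactants: 31 tert-butyl 2-({[(3R,4S,5S,6S)-5-ethenyl-6-(propan-2-yl)-1-oxaspiro[2.5]octane-4-carbonyl]oxy}methyl)prop-2-enoate
Product: 32 tert-butyl (5aR,6S,9R,9aS)-1-oxo-6-(propan-2-yl)-3,5a,6,7,8,9a-hexahydro-1H-spiro[2-benzoxepine-9,2'-oxirane]-4-carboxylate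
Conditions: RuCl2(H2IMes)(=CH-2-i-PrOC6H4) (second-generation Hoveyda–Grubbs catalyst, 10 mol%), toluene, 80 °C, 0.005 M
Reagents that add atoms: none
Why: Ring-closing metathesis between the vinyl group and the 1,1-disubstituted acrylate, held cis on ring B, should close the seven-membered lactone (ring C) with loss of ethene, the olefin geometry being fixed by the ring.

Step 20
Reactants: 19 (2E)-3-[(1S,6R)-3-(hydroxymethyl)-6-(propan-2-yl)cyclohex-2-en-1-yl]-2-{[(4-methoxyphenyl)methoxy]methyl}prop-2-enoic acid; 32 tert-butyl (5aR,6S,9R,9aS)-1-oxo-6-(propan-2-yl)-3,5a,6,7,8,9a-hexahydro-1H-spiro[2-benzoxepine-9,2'-oxirane]-4-carboxylate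
Product: 33 tert-butyl (5aR,6S,9R,9aS)-9-hydroxy-9-{[((2E)-3-[(1S,6R)-3-(hydroxymethyl)-6-(propan-2-yl)cyclohex-2-en-1-yl]-2-{[(4-methoxyphenyl)methoxy]methyl}prop-2-enoyl)oxy]methyl}-1-oxo-6-(propan-2-yl)-1,3,5a,6,7,8,9,9a-octahydro-2-benzoxepine-4-carboxylate
Conditions: Cs2CO3 (0.2 equiv), Bu4NBr (0.1 equiv), DMF, 60 °C
Reagents that add atoms: none
Why: SN2 opening of the 2,2-disubstituted epoxide at its CH2 terminus by the caesium carboxylate (the tertiary alkoxide is reprotonated by 19, so base is catalytic) should give the primary ester and the tertiary alcohol with the carbinol configuration retained, while the alcohols of 19 do not compete.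

Step 21
Reactants: 33 tert-butyl (5aR,6S,9R,9aS)-9-hydroxy-9-{[((2E)-3-[(1S,6R)-3-(hydroxymethyl)-6-(propan-2-yl)cyclohex-2-en-1-yl]-2-{[(4-methoxyphenyl)methoxy]methyl}prop-2-enoyl)oxy]methyl}-1-oxo-6-(propan-2-yl)-1,3,5a,6,7,8,9,9a-octahydro-2-benzoxepine-4-carboxylate
Product: 34 (5aR,6S,9R,9aS)-9-hydroxy-9-{[((2E)-2-(hydroxymethyl)-3-[(1S,6R)-3-(hydroxymethyl)-6-(propan-2-yl)cyclohex-2-en-1-yl]prop-2-enoyl)oxy]methyl}-1-oxo-6-(propan-2-yl)-1,3,5a,6,7,8,9,9a-octahydro-2-benzoxepine-4-carboxylic acid (target)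
Conditions: CF3CO2H/CH2Cl2 (1:4), anisole, 0 °C; then NaHCO3, MeOH/H2O; acidify to pH 4
Reagents that add atoms: none
Why: Acidolysis should cleave the tert-butyl ester (loss of isobutene) and the 4-methoxybenzyl ether (cation trapped by anisole) in one operation, and the mild methanolysis returns any trifluoroacetylated hydroxyl groups.

Compound list
1 | tert-butyldimethyl(prop-2-yn-1-yloxy)silane | C#CCO[Si](C)(C)C(C)(C)C | starting material
2 | 4-[(tert-butyldimethylsilyl)oxy]but-2-ynal | O=CC#CCO[Si](C)(C)C(C)(C)C | intermediate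
3 | nitromethane | C[N+](=O)[O-] | starting material
4 | 5-[(tert-butyldimethylsilyl)oxy]-1-nitropent-3-yn-2-ol (racemic) | O=[N+]([O-])CC(O)C#CCO[Si](C)(C)C(C)(C)C | intermediate
5 | tert-butyldimethyl{[(4E)-5-nitropent-4-en-2-yn-1-yl]oxy}silane | [O-][N+](=O)/C=C/C#CCO[Si](C)(C)C(C)(C)C | intermediate
6 | 3-methylbutanal | CC(C)CC=O | starting material
7 | (2R,3S)-6-[(tert-butyldimethylsilyl)oxy]-3-(nitromethyl)-2-(propan-2-yl)hex-4-ynal | O=C[C@H](C(C)C)[C@@H](C#CCO[Si](C)(C)C(C)(C)C)C[N+](=O)[O-] | intermediate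
8 | tert-butyldimethyl{[(4S,5S)-4-(nitromethyl)-5-(propan-2-yl)hept-6-en-2-yn-1-yl]oxy}silane | C=C[C@H](C(C)C)[C@@H](C#CCO[Si](C)(C)C(C)(C)C)C[N+](=O)[O-] | intermediate
9 | (4S,5S)-4-(dimethoxymethyl)-5-(propan-2-yl)hept-6-en-2-yn-1-ol | C=C[C@H](C(C)C)[C@@H](C#CCO)C(OC)OC | intermediate
10 | (2Z,4S,5S)-4-(dimethoxymethyl)-5-(propan-2-yl)-2-(tributylstannyl)hepta-2,6-dien-1-ol | OC/C([Sn](CCCC)(CCCC)CCCC)=C/[C@H]([C@H](C=C)C(C)C)C(OC)OC | intermediate
11 | (2Z,4S,5S)-4-(dimethoxymethyl)-2-iodo-5-(propan-2-yl)hepta-2,6-dien-1-ol | OC/C(I)=C/[C@H]([C@H](C=C)C(C)C)C(OC)OC | intermediate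
12 | 9-{(3R,4S,5Z)-7-[(9-borabicyclo[3.3.1]nonan-9-yl)oxy]-4-(dimethoxymethyl)-6-iodo-3-(propan-2-yl)hept-5-en-1-yl}-9-borabicyclo[3.3.1]nonane | C1CCC2CCCC1B2OC/C(I)=C/[C@H]([C@H](CCB1C2CCCC1CCC2)C(C)C)C(OC)OC | intermediate
13 | [(3S,4R)-3-(dimethoxymethyl)-4-(propan-2-yl)cyclohex-1-en-1-yl]methanol | OCC1=C[C@H]([C@H](CC1)C(C)C)C(OC)OC | intermediate
14 | (1S,6R)-3-(hydroxymethyl)-6-(propan-2-yl)cyclohex-2-ene-1-carbaldehyde | OCC1=C[C@H]([C@H](CC1)C(C)C)C=O | intermediate
15 | ethyl 2-(diethoxyphosphoryl)prop-2-enoate | C=C(C(=O)OCC)P(=O)(OCC)OCC | starting material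
16 | (4-methoxyphenyl)methanol | COc1ccc(CO)cc1 | starting material
17 | sodium salt of the carbanion of ethyl 2-(diethoxyphosphoryl)-3-[(4-methoxyphenyl)methoxy]propanoate | CCOC(=O)[C-](COCc1ccc(OC)cc1)P(=O)(OCC)OCC.[Na+] | intermediate
18 | ethyl (2E)-3-[(1S,6R)-3-(hydroxymethyl)-6-(propan-2-yl)cyclohex-2-en-1-yl]-2-{[(4-methoxyphenyl)methoxy]methyl}prop-2-enoate | OCC1=C[C@H]([C@H](CC1)C(C)C)/C=C(\COCc1ccc(OC)cc1)C(=O)OCC | intermediate
19 | (2E)-3-[(1S,6R)-3-(hydroxymethyl)-6-(propan-2-yl)cyclohex-2-en-1-yl]-2-{[(4-methoxyphenyl)methoxy]methyl}prop-2-enoic acid | OCC1=C[C@H]([C@H](CC1)C(C)C)/C=C(\COCc1ccc(OC)cc1)C(=O)O | intermediate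
20 | but-3-en-2-one | CC(=O)C=C | starting material
21 | (2S)-5-oxo-2-(propan-2-yl)hexanal | O=C[C@H](C(C)C)CCC(C)=O | intermediate
22 | (4S)-4-(propan-2-yl)cyclohex-2-en-1-one | O=C1C=C[C@H](C(C)C)CC1 | intermediate
23 | propa-1,2-diene | C=C=C | starting material
24 | (1R,5S,6S)-8-methylidene-5-(propan-2-yl)bicyclo[4.2.0]octan-2-one | O=C1CC[C@@H](C(C)C)[C@@H]2CC(=C)[C@H]12 | intermediate
25 | (1R,2R,5S,6S)-8-methylidene-5-(propan-2-yl)spiro[bicyclo[4.2.0]octane-2,2'-oxirane] | C1O[C@@]12CC[C@@H](C(C)C)[C@@H]3CC(=C)[C@H]23 | intermediate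
26 | (1S,2R,5S,6S)-5-(propan-2-yl)spiro[bicyclo[4.2.0]octane-2,2'-oxiran]-8-one | C1O[C@@]12CC[C@@H](C(C)C)[C@@H]3CC(=O)[C@H]23 | intermediate
27 | trimethyl{[(1S,2R,5S,6R)-5-(propan-2-yl)spiro[bicyclo[4.2.0]oct-7-ene-2,2'-oxiran]-8-yl]oxy}silane | C1O[C@@]12CC[C@@H](C(C)C)[C@@H]3C=C(O[Si](C)(C)C)[C@H]23 | intermediate
28 | lactol tautomer of (3R,4S,5S,6S)-5-formyl-6-(propan-2-yl)-1-oxaspiro[2.5]octane-4-carboxylic acid (cis-fused γ-hydroxy lactone, both anomers) | C1O[C@@]12CC[C@@H](C(C)C)[C@@H]3C(O)OC(=O)[C@H]23 | intermediate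
29 | (3R,4S,5S,6S)-5-ethenyl-6-(propan-2-yl)-1-oxaspiro[2.5]octane-4-carboxylic acid | C1O[C@@]12CC[C@@H](C(C)C)[C@H](C=C)[C@@H]2C(=O)O | intermediate
30 | tert-butyl 2-(bromomethyl)prop-2-enoate | C=C(CBr)C(=O)OC(C)(C)C | starting material
31 | tert-butyl 2-({[(3R,4S,5S,6S)-5-ethenyl-6-(propan-2-yl)-1-oxaspiro[2.5]octane-4-carbonyl]oxy}methyl)prop-2-enoate | C1O[C@@]12CC[C@@H](C(C)C)[C@H](C=C)[C@@H]2C(=O)OCC(=C)C(=O)OC(C)(C)C | intermediate
32 | tert-butyl (5aR,6S,9R,9aS)-1-oxo-6-(propan-2-yl)-3,5a,6,7,8,9a-hexahydro-1H-spiro[2-benzoxepine-9,2'-oxirane]-4-carboxylate | C1O[C@@]12CC[C@@H](C(C)C)[C@@H]3C=C(C(=O)OC(C)(C)C)COC(=O)[C@H]23 | intermediate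
33 | tert-butyl (5aR,6S,9R,9aS)-9-hydroxy-9-{[((2E)-3-[(1S,6R)-3-(hydroxymethyl)-6-(propan-2-yl)cyclohex-2-en-1-yl]-2-{[(4-methoxyphenyl)methoxy]methyl}prop-2-enoyl)oxy]methyl}-1-oxo-6-(propan-2-yl)-1,3,5a,6,7,8,9,9a-octahydro-2-benzoxepine-4-carboxylate | OCC1=C[C@H]([C@H](CC1)C(C)C)/C=C(\COCc1ccc(OC)cc1)C(=O)OC[C@@]1(O)CC[C@@H](C(C)C)[C@@H]2C=C(C(=O)OC(C)(C)C)COC(=O)[C@@H]21 | intermediate
34 | (5aR,6S,9R,9aS)-9-hydroxy-9-{[((2E)-2-(hydroxymethyl)-3-[(1S,6R)-3-(hydroxymethyl)-6-(propan-2-yl)cyclohex-2-en-1-yl]prop-2-enoyl)oxy]methyl}-1-oxo-6-(propan-2-yl)-1,3,5a,6,7,8,9,9a-octahydro-2-benzoxepine-4-carboxylic acid | CC(C)[C@H]1CCC(CO)=C[C@H]1/C=C(\CO)C(=O)OC[C@@]1(O)CC[C@@H](C(C)C)[C@@H]2C=C(C(=O)O)COC(=O)[C@@H]21 | target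

Total step count: 21 (steps 1–10 for acid 19, steps 11–19 for epoxide 32, steps 20 and 21 for union and deprotection).
Longest linear sequence: 12 steps (steps 1–10, 20, 21, from compound 1).

Steps most likely to fail

Step 7 (key step). If transmetalation to the hindered, α-branched alkenylpalladium iodide is slow, the alkylborane may be lost to protodeboronation or the alkylpalladium to β-hydride elimination, and intermolecular coupling may compete with ring closure. The fallback forms the same bond by reductive cross-electrophile coupling and sets out from 11. Silylation (TBSCl, imidazole) would give the tert-butyldimethylsilyl ether of 11 F1. Hydroboration–oxidation (9-BBN; NaBO3) would give the primary alcohol F2, and iodination (I2, PPh3, imidazole) the alkyl/alkenyl diiodide F3. Nickel-catalysed intramolecular reductive coupling (NiBr2(dme), 4,4'-di-tert-butyl-2,2'-bipyridine, zinc dust, DMA) would then give the cyclohexene silyl ether F4, which Bu4NF would desilylate to 13, where the route is rejoined.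

Step 19. Ring closure may stall because the ester tether prefers its extended conformation and the 1,1-disubstituted acrylate is a reluctant metathesis partner, so that oligomerization through the vinyl group takes over. The fallback builds the olefin first and closes ring C by lactonization; it sets out from lactol 28 and makes steps 17 and 18 unnecessary. Horner–Wadsworth–Emmons reaction of 28 (NaH, THF) with tert-butyl 2-(diethoxyphosphoryl)-3-[(4-methoxyphenyl)methoxy]propanoate F5 would give the E enoate acid F6. Reagent F5 would be prepared from tert-butyl diethylphosphonoacetate, NaH and 4-methoxybenzyl chloromethyl ether. DDQ (CH2Cl2/H2O) would free the hydroxy acid F7, and Yamaguchi lactonization (2,4,6-trichlorobenzoyl chloride, Et3N, then DMAP, toluene, high dilution) would return to 32.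

Step 20. The acid may attack the epoxide CH2 only sluggishly because it sits next to a quaternary carbon, and prolonged heating may bring on base-induced β-elimination of the epoxide toward the C9a–H or attack on the lactone. The fallback hands the epoxide opening to a cheap nucleophile used in excess and unites the halves by olefination; it sets out from 32 and aldehyde 14 and makes steps 9 and 10 unnecessary. Carbanion 17, made as in step 9, would be protonated (AcOH) to the neutral phosphonate ethyl ester F8 and saponified (LiOH) to the phosphono acid F9. The caesium salt of F9 (DMF, 60 °C) would open 32 at CH2 to the ring B/C phosphonoacetate F10. Horner–Wadsworth–Emmons reaction of F10 with 14 (LiCl, i-Pr2NEt, MeCN) would then give 33, where the route is rejoined.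

Further compounds
F1 | step 7 | tert-butyl{[(2Z,4S,5S)-4-(dimethoxymethyl)-2-iodo-5-(propan-2-yl)hepta-2,6-dien-1-yl]oxy}dimethylsilane | CC(C)(C)[Si](C)(C)OC/C(I)=C/[C@H]([C@H](C=C)C(C)C)C(OC)OC
F2 | step 7 | (3R,4S,5Z)-7-[(tert-butyldimethylsilyl)oxy]-4-(dimethoxymethyl)-6-iodo-3-(propan-2-yl)hept-5-en-1-ol | CC(C)(C)[Si](C)(C)OC/C(I)=C/[C@H]([C@H](CCO)C(C)C)C(OC)OC
F3 | step 7 | tert-butyl{[(2Z,4S,5R)-4-(dimethoxymethyl)-2,7-diiodo-5-(propan-2-yl)hept-2-en-1-yl]oxy}dimethylsilane | CC(C)(C)[Si](C)(C)OC/C(I)=C/[C@H]([C@H](CCI)C(C)C)C(OC)OC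
F4 | step 7 | tert-butyl{[(3S,4R)-3-(dimethoxymethyl)-4-(propan-2-yl)cyclohex-1-en-1-yl]methoxy}dimethylsilane | CC(C)(C)[Si](C)(C)OCC1=C[C@H]([C@H](CC1)C(C)C)C(OC)OC
F5 | step 19 | tert-butyl 2-(diethoxyphosphoryl)-3-[(4-methoxyphenyl)methoxy]propanoate | CCOP(=O)(OCC)C(COCc1ccc(OC)cc1)C(=O)OC(C)(C)C
F6 | step 19 | (3R,4S,5R,6S)-5-[(1E)-3-tert-butoxy-2-{[(4-methoxyphenyl)methoxy]methyl}-3-oxoprop-1-en-1-yl]-6-(propan-2-yl)-1-oxaspiro[2.5]octane-4-carboxylic acid | C1O[C@@]12CC[C@@H](C(C)C)[C@H](/C=C(\COCc3ccc(OC)cc3)C(=O)OC(C)(C)C)[C@@H]2C(=O)O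
F7 | step 19 | (3R,4S,5R,6S)-5-[(1E)-3-tert-butoxy-2-(hydroxymethyl)-3-oxoprop-1-en-1-yl]-6-(propan-2-yl)-1-oxaspiro[2.5]octane-4-carboxylic acid | C1O[C@@]12CC[C@@H](C(C)C)[C@H](/C=C(\CO)C(=O)OC(C)(C)C)[C@@H]2C(=O)O
F8 | step 20 | ethyl 2-(diethoxyphosphoryl)-3-[(4-methoxyphenyl)methoxy]propanoate | CCOC(=O)C(COCc1ccc(OC)cc1)P(=O)(OCC)OCC
F9 | step 20 | 2-(diethoxyphosphoryl)-3-[(4-methoxyphenyl)methoxy]propanoic acid | OC(=O)C(COCc1ccc(OC)cc1)P(=O)(OCC)OCC
F10 | step 20 | tert-butyl (5aR,6S,9R,9aS)-9-{[(2-(diethoxyphosphoryl)-3-[(4-methoxyphenyl)methoxy]propanoyl)oxy]methyl}-9-hydroxy-1-oxo-6-(propan-2-yl)-1,3,5a,6,7,8,9,9a-octahydro-2-benzoxepine-4-carboxylate | CCOP(=O)(OCC)C(COCc1ccc(OC)cc1)C(=O)OC[C@@]1(O)CC[C@@H](C(C)C)[C@@H]2C=C(C(=O)OC(C)(C)C)COC(=O)[C@@H]21
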